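(Its constants belong to no real substance; the flask was simulated.)

If a product is lost to its own starting material at a rate proportional to both, the share that survives should depend on how long the product has stood and in how much of that material. Here the target is the product and the substrate attacks it.

the same everywhere: free catalyst 5.0 mM; time 12 h

|  | substrate | coupling partner | remark |
|---|---|---|---|
| maple | 0.050 M (fed, over 10 h) | 0.0550 M | all else is in the flask from the start; the feed brings no volume worth counting |
| ash | 0.050 M | 0.0550 M (fed, over 10 h) | all else is in the flask from the start; the feed brings no volume worth counting |
| birch | 0.050 M | 0.0550 M | everything together at the start |
| elm | 0.050 M | 0.0550 M (fed, over 1.0 h) | all else is in the flask from the start; the feed brings no volume worth counting |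

1. the flask with the highest share of target in target plus side product ("all alike" if they lie within 1.5 percentage points) (maple / ash / birch / elm / all alike)
2. share of target in target plus side product at the end, maple
3. share of target in target plus side product at the end, ash
4. share of target in target plus side product at the end, birch
5. share of target in target plus side product at the end, elm

- a species is counted by the substrate in it: one side product counts as two
- run time (maple): 12 h

Free catalyst takes up substrate to give catalyst intermediate A, which takes up coupling partner to give catalyst intermediate B, which releases target and free catalyst. Beside this loop, substrate and target give side product, with constant 0.70 /M/h.

I wanted the pace of the loop first. In birch, at the charged amounts, one turn costs its three waits added: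

turn = 3.53 h, so target comes at 1.42 mM/h

Each target then faces a pseudo-first-order loss, the constant times [substrate], and each side product counts 2. I therefore reckoned:

exposure = 2 × constant × mean [substrate] × mean age of the target
share = 1 / (1 + exposure)

In birch I took a straight target line, so the age was 6.00 h, and a mean [substrate] of 0.0415 M. That gave 74.2%.

In elm I let the start slip by 0.500 h, so the age was 5.75 h and the share 75.0%.

In maple the feed brings 5.00 mM/h, faster than the pace I had reckoned for birch, so I took [substrate] as a bare ramp with a mean of 0.0292 M. The wait for substrate is longer at that mean than at the full charge, so I bent the maple target line upward like a square, which gave an age of 4.00 h and a share of 86.0%.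

For ash I took the mean of the birch and maple ages, 5.00 h, with birch's [substrate], and got 77.5%. I committed to maple.

The weak link was the plain mean: the side step goes as [substrate] times target, so the mean I needed was one weighted by the target then standing. In birch, with both lines straight, that weighted mean falls at 8.00 h, which gives 0.03867 M. This yields the quantity I carried on, the target's exposure 0.325, and a birch share of 75.5%.

The forecast gave maple as best, with 82%, 78%, 77% and 77% for maple, ash, birch and elm, saying “Feeding substrate keeps it low while target builds up”.

The simulation gave maple, with 82.9%, 79.6%, 76.4% and 76.6% in the same order.

    catalyst intermediate B → free catalyst + target (k1 = 0.97 /h)
    substrate + free catalyst → catalyst intermediate A (k2 = 14 /M/h)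
    coupling partner + catalyst intermediate A → catalyst intermediate B (k3 = 17 /M/h)
    substrate + target → side product (k4 = 0.70 /M/h)

Maple held target of 4.31% of the substrate charged after 6.00 h and 15.8% after 12.0 h, so the earlier reading was about a quarter of the later one. For a neighbour of birch charged with 0.085 M of substrate, I reckoned the loop at 1.70 mM/h and the weighted [substrate] at 0.0714 M. Birch's exposure then scaled to 0.600, a share of 62.5%, and that neighbour gave 62.7%.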